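The time asked, 15 min, lies later than the last readings at 10.0 min, but the noon run moves by about its scatter of 2 percentage points from 4.00 min to 10.0 min: D goes from 21% to 19%, L from 24% to 22%. So I read the end of the flask as a plateau and count turnovers.

| flask | E | J | remark | time |
|---|---|---|---|---|
| midnight | 0.050 M | 0.032 M | run made earlier |  |
| winter | 0.050 M | 0.071 M | run made earlier |  |
| noon | 0.075 M | 0.0475 M | run made earlier |  |
| flask | 0.050 M | 0.0475 M |  | 15 min |

| run | time / min | D / % | L / % |
|---|---|---|---|
| midnight | 1.00 | 15 | 7 |
| midnight | 3.00 | 20 | 17 |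
| midnight | 6.00 | 23 | 20 |
| midnight | 10.0 | 19 | 21 |
| winter | 1.00 | 17 | 20 |
| winter | 3.00 | 12 | 50 |
| winter | 6.00 | 9 | 60 |
| winter | 10.0 | 8 | 65 |
| noon | 0.667 | 12 | 9 |
| noon | 1.50 | 21 | 12 |
| noon | 4.00 | 21 | 24 |
| noon | 10.0 | 19 | 22 |

(scatter of a reading: 2 percentage points)

- share of D in D plus L at 8.0 s
- share of D in D plus L at 80 s
- share of D in D plus L at 15 min
- which of D and L there is more of at 15 min

- the numbers in the tables scatter by 2 percentage points (one standard deviation)

If each D holds one J, each L two, and the J charged ends up in these two, the plateau should obey D + 2L = n, where n is my turnover budget, the J charged per E charged, for this flask 95.0%. The runs bear this out: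

midnight: n = 64.0%, D + 2L = 61.0%
winter: n = 142%, D + 2L = 138%
noon: n = 63.3%, D + 2L = 63.0%

The budget is a plateau rule, so it gives no share at 8.0 s or 80 s. For the end I need one more relation, and a first guess draws a straight line in n between the midnight and winter end readings of D:

D = 14.6%, L = (n − D)/2 = 40.2%, share 26.6%

That line is the weak link, since in the winter run D falls from 17% to 8% while L climbs from 20% to 65%, so I take D to be made and then consumed in a chain. Let x be the part of the charge in neither D nor L, so x = 1 − (n + D)/2. A selectivity factor of 3, the rate constant of the second step over that of the first, gives D = (x − x·x·x)/2, which comes close to the midnight reading of 19% at 10.0 min, where x = 60.0% gives 19.2%. Reforged from the first guess: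

x = 45.2%, D = 18.0%, L = 38.5%, share 31.9%

I commit to that share, with L ahead.

The forecast, a little lower at the end, says 90%, 53%, 31% and L ahead, holding that “After J is gone everything is flat”.

The flask gives 93.0%, 54.3% and 32.4%, with L ahead.

    J + Q ⇌ G (K = 184 /M, k = 0.313 /M/s)
    E → Z (k = 0.0107 /s)
    E → X (k = 0.0393 /s)
    J + D → L (k = 0.567 /M/s)
    J + X → D (k = 0.333 /M/s)
    Z → Q (k = 0.00146 /s)

In this flask at 15 min D stands at 18.1% and L at 37.9%, and with G, which also holds J, and the free J, 0.159% of its own charge, the count comes to 95.0% of the E charged against n = 95.0%. Charging 0.085 M of E instead cuts the budget of the neighbouring flask to 55.9%. Starting from the midnight D, the same reckoning gives x = 62.6%, D = 19.0% and L = 18.4%, a share of 50.8%. That neighbouring flask stands at 15 min with D ahead of L, at 20.4% against 17.6%, a share of 53.6%.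

All runs come from a simulation with made-up constants; scatter was added.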